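**Retrosynthesis**
- Asbestinin 16 comes from late-stage octanoylation and allylic oxidation to the enone, after a macrocyclic oxocarbenium/allylsilane (Sakurai) closure that forms Cc–Cb and the THF/oxonane bridge last.
- That macrocyclisation needs a cyclohexane–THF-acetal–oxepane core. The oxepane is closed by a tertiary alcohol displacing a primary triflate.
- The cyclohexene and γ-lactone come from an intramolecular Diels–Alder (the key step) of a 4-methylpentadienoate ester of an (E)-allylic alcohol.
- That alcohol comes from chelation-controlled alkenylation of an α-hydroxy quaternary aldehyde. The quaternary carbon comes from (S)-lactic acid, the CH(CH3)CH2O centre from the (S)-Roche ester, and the diene acid from methacrolein.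
- Ring order: cyclohexene + γ-lactone (Diels–Alder), then oxepane, then THF/oxonane (macrocyclisation).

Assumption: the Diels–Alder gives the cis-fused lactone with the Cd substituent trans to the new Ce–Cf bond, and any minor diastereomer is separated. The Cp carbinol epimers are not distinguished because Cp is later oxidised.

Atom labels used in "Why": Ca is the exocyclic-methylene carbon, Cb the CH2 next to it, Cc the ether CH bearing Cb, Cd the ether CH bearing Cm, Cm the quaternary C(Me)–O, Cn the CH–OOct, Co the CH2, Cp the ketone. Ce and Cj are the cyclohexane ring-fusion carbons, Cf the ring carbon bearing Ck, Ch the ring CHMe, Ci the ring CH–OAc, Ck the CH(CH3) of the oxepane, and Cl the OCH2.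

---

**Step 1**
Reactants: 1 methyl (S)-3-hydroxy-2-methylpropanoate
Product: 2 methyl (S)-3-(TBSO)-2-methylpropanoate
Conditions: TBSCl, imidazole, CH2Cl2, 0 °C→rt
Reagents that add atoms: TBSCl, CC(C)(C)[Si](C)(C)Cl
Why: Silylation of the primary alcohol (protection) leaves the Roche stereocentre untouched.

**Step 2**
Reactants: 2
Product: 3 (S)-3-(TBSO)-2-methylpropanal
Conditions: DIBAL-H, CH2Cl2, −78 °C; use crude at once
Reagents that add atoms: none
Why: Partial ester reduction gives the α-methyl aldehyde without epimerising the adjacent stereocentre at −78 °C.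

**Step 3**
Reactants: 3
Product: 4 (E)-vinyl iodide, TBSO–CH2–CH(CH3)–CH=CH–I
Conditions: CHI3, CrCl2, THF, 0 °C
Reagents that add atoms: iodoform, IC(I)I
Why: Takai olefination is E-selective and proceeds without epimerisation, so Ck is preserved (it becomes the CH(CH3)CH2O centre).

**Step 4**
Reactants: 5 (S)-lactic acid; 6 pivalaldehyde
Product: 7 (2S,5S)-2-tert-butyl-5-methyl-1,3-dioxolan-4-one
Conditions: cat. TsOH, pentane, Dean–Stark reflux; isolate the cis isomer
Reagents that add atoms: none
Why: Acetalisation gives the cis acetal with the t-Bu-bearing carbon set by the lactic acid centre (self-regeneration of stereocentres, no external chiral element).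

**Step 5**
Reactants: 7
Product: 8 5-(benzyloxymethyl)-2-tert-butyl-5-methyl-dioxolan-4-one, CH2OBn trans to t-Bu
Conditions: LDA, THF, −78 °C; then BnOCH2Cl, DMPU, −78→−40 °C
Reagents that add atoms: benzyl chloromethyl ether, ClCOCc1ccccc1
Why: Enolate alkylation occurs trans to t-Bu with net retention at C5, so the lactic acid configuration becomes the quaternary Cm centre.

**Step 6**
Reactants: 8
Product: 9 (S)-3-(benzyloxy)-2-methylpropane-1,2-diol
Conditions: LiAlH4, THF, 0 °C
Reagents that add atoms: none
Why: Ester and acetal are reduced (tBuCH2OH is a by-product); no stereocentre is touched.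

**Step 7**
Reactants: 9
Product: 10 primary TBDPS ether of 9 (the free CH2OH carbon is Cn)
Conditions: TBDPSCl, imidazole, DMF, 0 °C→rt
Reagents that add atoms: TBDPSCl, CC(C)(C)[Si](c1ccccc1)(c1ccccc1)Cl
Why: Only the unhindered primary hydroxyl is silylated, which differentiates the two CH2O arms.

**Step 8**
Reactants: 10
Product: 11 3-(TBDPSO)-2-methylpropane-1,2-diol (free CH2OH on the former OBn arm, the future Cd)
Conditions: H2 (1 atm), 10% Pd/C, EtOAc, rt
Reagents that add atoms: none
Why: Hydrogenolysis removes the benzyl group without affecting the silyl ether.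

**Step 9**
Reactants: 11
Product: 12 3-(TBDPSO)-2-hydroxy-2-methylpropanal
Conditions: Dess–Martin periodinane, NaHCO3, CH2Cl2, 0 °C
Reagents that add atoms: none
Why: The aldehyde sits next to a quaternary carbon, so it cannot epimerise and is configurationally stable.

**Step 10**
Reactants: 12; 4
Product: 13 (4E)-1-(TBDPSO)-7-(TBSO)-2,6-dimethylhept-4-ene-2,3-diol (stereochemistry as in the list)
Conditions: 4 (3 equiv) + i-PrMgCl·LiCl (3 equiv), THF, −40 °C, then 12, −78→−30 °C
Reagents that add atoms: none
Why: Iodine–magnesium exchange gives the E-alkenyl Grignard, which adds in a chelation-controlled (Cram-chelate) mode through the magnesium alkoxide of the tertiary α-OH, from the face bearing the smaller Me group, setting Cd with the required relative configuration to Cm.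

**Step 11**
Reactants: 14 methacrolein; 15 malonic acid
Product: 16 (2E)-4-methylpenta-2,4-dienoic acid
Conditions: pyridine, cat. piperidine, 100 °C
Reagents that add atoms: none
Why: Knoevenagel–Doebner condensation with decarboxylation gives the E-dienoic acid.

**Step 12**
Reactants: 13; 16
Product: 17 the 3-O-(2E)-4-methylpentadienoyl ester of 13
Conditions: 2,4,6-Cl3C6H2COCl, Et3N, THF; then 13, DMAP, toluene, 50 °C
Reagents that add atoms: none
Why: Yamaguchi esterification acylates only the secondary allylic OH; the hindered tertiary OH does not react.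

**Step 13**
Reactants: 17
Product: 18 cis-fused cyclohexene γ-lactone (intramolecular Diels–Alder adduct)
Conditions: toluene (0.02 M), BHT, 190 °C, sealed tube, 36 h
Reagents that add atoms: none
Why: In this intramolecular Diels–Alder the (E)-alkene fixes Cd and Ck trans. The tether stereocentre Cd, with its bulky substituent pseudo-equatorial, selects the alkene face and so sets Ce, Cf and Cj, and the compact endo transition state gives the cis-fused lactone.

**Step 14**
Reactants: 18
Product: 19 the Ck–CH2OH lactone
Conditions: CSA (0.1 equiv), MeOH/CH2Cl2 1:1, 0 °C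
Reagents that add atoms: none
Why: A primary TBS ether is cleaved selectively in the presence of the TBDPS ether.

**Step 15**
Reactants: 19
Product: 20 oxepane-bridged lactone
Conditions: Tf2O, 2,6-di-tert-butyl-4-methylpyridine, CH2Cl2, −78→25 °C
Reagents that add atoms: none
Why: The primary alcohol is triflated selectively and the tertiary alcohol closes the 7-membered ring by intramolecular SN2 under non-basic conditions, which avoids lactone translactonisation and leaves Cm unchanged.

**Step 16**
Reactants: 20
Product: 21 lactol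
Conditions: DIBAL-H (1.1 equiv), CH2Cl2, −78 °C
Reagents that add atoms: none
Why: Selective lactone-to-lactol reduction; the anomeric centre is temporary.

**Step 17**
Reactants: 21
Product: 22 methyl acetal (anomeric mixture)
Conditions: MeOH, cat. CSA, CH2Cl2, 0 °C→rt
Reagents that add atoms: methanol, CO
Why: Acetalisation gives a base-stable oxocarbenium precursor for the final ring closure.

**Step 18**
Reactants: 22
Product: 23 secondary alcohol at Ci, with the methyl at Ch set
Conditions: 9-BBN, THF, 0→25 °C; then NaOH, H2O2, 0 °C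
Reagents that add atoms: hydrogen peroxide, OO
Why: Hydroboration puts boron on the less substituted Ci from the convex face, anti to the lactone-derived acetal ring. This sets H at Ch (Me up, as in the target) and leaves a temporary OH at Ci that is trans to the target.

**Step 19**
Reactants: 23
Product: 24 Ci ketone
Conditions: Dess–Martin periodinane, NaHCO3, CH2Cl2, rt
Reagents that add atoms: none
Why: Oxidation of the secondary alcohol removes the wrong Ci configuration.

**Step 20**
Reactants: 24
Product: 25 Ci alcohol with OH on the same face as the acetal carbon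
Conditions: L-Selectride, THF, −78 °C
Reagents that add atoms: none
Why: The bulky hydride enters from the open convex face, opposite the cis-fused acetal ring and the Ch methyl, so the OH ends up cis to them as in the target.

**Step 21**
Reactants: 25
Product: 26 Ci acetate
Conditions: Ac2O, pyridine, cat. DMAP, CH2Cl2, rt
Reagents that add atoms: acetic anhydride, CC(=O)OC(C)=O
Why: Acetylation installs the C–OAc group of the target.

**Step 22**
Reactants: 26
Product: 27 primary alcohol at Cn
Conditions: TBAF, AcOH, THF, 0→25 °C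
Reagents that add atoms: none
Why: Buffered fluoride removes TBDPS without cleaving the acetate or the acetal.

**Step 23**
Reactants: 27
Product: 28 aldehyde at Cn
Conditions: Dess–Martin periodinane, NaHCO3, CH2Cl2, rt
Reagents that add atoms: none
Why: The neopentyl aldehyde next to the quaternary Cm cannot epimerise.

**Step 24**
Reactants: 28
Product: 29 homoallylic alcohol at Cn
Conditions: allylSnBu3 (3 equiv), MgBr2·OEt2 (3 equiv), CH2Cl2, −78→−20 °C
Reagents that add atoms: allyltributylstannane, C=CC[Sn](CCCC)(CCCC)CCCC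
Why: Chelation-controlled allylation through the oxepane oxygen on Cm attacks from the face bearing Me, giving the Cn configuration required by the target.

**Step 25**
Reactants: 29
Product: 30 Cn–OTES ether
Conditions: TESOTf, 2,6-lutidine, CH2Cl2, −78 °C
Reagents that add atoms: TESOTf, CC[Si](CC)(CC)OS(=O)(=O)C(F)(F)F
Why: Protection prevents later attack of the Cn oxygen on the oxocarbenium ion.

**Step 26**
Reactants: 30
Product: 31 aldehyde at Cp
Conditions: O3, CH2Cl2, −78 °C; then PPh3
Reagents that add atoms: ozone, O=[O+][O-]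
Why: Ozonolysis cleaves the terminal alkene; it is the only alkene left, because the ring alkene was consumed in Step 18.

**Step 27**
Reactants: 31; 32 2-bromo-3-(trimethylsilyl)prop-1-ene
Product: 33 bis-TES allylsilane at Cp
Conditions: 32, Mg, THF, 25 °C; add 31, −78 °C; then TESCl, −78→0 °C
Reagents that add atoms: triethylsilyl chloride, CC[Si](CC)(CC)Cl
Why: Grignard addition to the aldehyde builds the 2-(silylmethyl)allyl carbinol in one pot; the Cp stereocentre is later destroyed, so epimers do not matter.

**Step 28**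
Reactants: 33
Product: 34 macrocycle with the THF/oxonane bridge
Conditions: BF3·OEt2 (2 equiv), CH2Cl2 (2 mM), −78→−40 °C
Reagents that add atoms: none
Why: BF3 ionises the methyl acetal to an oxocarbenium ion and the tethered allylsilane attacks it through its CH2= terminus (intramolecular Hosomi–Sakurai allylation), forming Cc–Cb and the exocyclic methylene; the 2,5-cis bridging across the THF fixes Cc.

**Step 29**
Reactants: 34
Product: 35 diol (Cn–OH, Cp–OH)
Conditions: HF·pyridine, pyridine, THF, 0 °C
Reagents that add atoms: none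
Why: Both TES ethers are removed; the acetate and exocyclic alkene are untouched.

**Step 30**
Reactants: 35
Product: 36 hydroxy-enone (Cp ketone, Cn–OH)
Conditions: activated MnO2, CH2Cl2, 25 °C
Reagents that add atoms: none
Why: MnO2 oxidises only the allylic carbinol to the α-methylene ketone and leaves the saturated Cn–OH.

**Step 31**
Reactants: 36
Product: 37 asbestinin 16
Conditions: octanoyl chloride, pyridine, cat. DMAP, CH2Cl2, 0 °C
Reagents that add atoms: octanoyl chloride, CCCCCCCC(=O)Cl
Why: Esterification of the only free hydroxyl completes the target, and no stereocentre is touched.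

---

**Compound list**

1 | methyl (S)-3-hydroxy-2-methylpropanoate | COC(=O)[C@@H](C)CO | starting material
2 | methyl (S)-3-(TBSO)-2-methylpropanoate | COC(=O)[C@@H](C)CO[Si](C)(C)C(C)(C)C | intermediate
3 | (S)-3-(TBSO)-2-methylpropanal | O=C[C@@H](C)CO[Si](C)(C)C(C)(C)C | intermediate
4 | (E)-vinyl iodide from 3 | I/C=C/[C@@H](C)CO[Si](C)(C)C(C)(C)C | intermediate
5 | (S)-lactic acid | C[C@H](O)C(=O)O | starting material
6 | pivalaldehyde | CC(C)(C)C=O | starting material
7 | (2S,5S)-2-tert-butyl-5-methyl-1,3-dioxolan-4-one | O=C1O[C@@H](C(C)(C)C)O[C@H]1C | intermediate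
8 | 5-(benzyloxymethyl) dioxolanone | O=C1O[C@@H](C(C)(C)C)O[C@]1(C)COCc1ccccc1 | intermediate
9 | (S)-3-(benzyloxy)-2-methylpropane-1,2-diol | C[C@](O)(CO)COCc1ccccc1 | intermediate
10 | primary TBDPS ether of 9 | C[C@](O)(CO[Si](c1ccccc1)(c1ccccc1)C(C)(C)C)COCc1ccccc1 | intermediate
11 | debenzylated diol | C[C@](O)(CO[Si](c1ccccc1)(c1ccccc1)C(C)(C)C)CO | intermediate
12 | α-hydroxy aldehyde | C[C@](O)(CO[Si](c1ccccc1)(c1ccccc1)C(C)(C)C)C=O | intermediate
13 | (4E)-allylic alcohol/tertiary alcohol | C[C@](O)(CO[Si](c1ccccc1)(c1ccccc1)C(C)(C)C)[C@@H](O)/C=C/[C@@H](C)CO[Si](C)(C)C(C)(C)C | intermediate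
14 | methacrolein | C=C(C)C=O | starting material
15 | malonic acid | OC(=O)CC(=O)O | starting material
16 | (2E)-4-methylpenta-2,4-dienoic acid | OC(=O)/C=C/C(C)=C | intermediate
17 | dienoate ester (Diels–Alder precursor) | C[C@](O)(CO[Si](c1ccccc1)(c1ccccc1)C(C)(C)C)[C@@H](OC(=O)/C=C/C(C)=C)/C=C/[C@@H](C)CO[Si](C)(C)C(C)(C)C | intermediate
18 | cis-fused cyclohexene γ-lactone | C[C@](O)(CO[Si](c1ccccc1)(c1ccccc1)C(C)(C)C)[C@H]1OC(=O)[C@@H]2C=C(C)C[C@@H]([C@@H](C)CO[Si](C)(C)C(C)(C)C)[C@H]12 | intermediate
19 | Ck–CH2OH lactone | C[C@](O)(CO[Si](c1ccccc1)(c1ccccc1)C(C)(C)C)[C@H]1OC(=O)[C@@H]2C=C(C)C[C@@H]([C@@H](C)CO)[C@H]12 | intermediate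
20 | oxepane lactone | O=C1O[C@H]2[C@@H]3[C@H]1C=C(C)C[C@H]3[C@@H](C)CO[C@@]2(C)CO[Si](c4ccccc4)(c4ccccc4)C(C)(C)C | intermediate
21 | lactol | OC1O[C@H]2[C@@H]3[C@H]1C=C(C)C[C@H]3[C@@H](C)CO[C@@]2(C)CO[Si](c4ccccc4)(c4ccccc4)C(C)(C)C | intermediate
22 | methyl acetal | COC1O[C@H]2[C@@H]3[C@H]1C=C(C)C[C@H]3[C@@H](C)CO[C@@]2(C)CO[Si](c4ccccc4)(c4ccccc4)C(C)(C)C | intermediate
23 | Ci alcohol (hydroboration product) | COC1O[C@H]2[C@@H]3[C@H]1[C@@H](O)[C@H](C)C[C@H]3[C@@H](C)CO[C@@]2(C)CO[Si](c4ccccc4)(c4ccccc4)C(C)(C)C | intermediate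
24 | Ci ketone | COC1O[C@H]2[C@@H]3[C@H]1C(=O)[C@H](C)C[C@H]3[C@@H](C)CO[C@@]2(C)CO[Si](c4ccccc4)(c4ccccc4)C(C)(C)C | intermediate
25 | Ci alcohol (OH cis to the acetal carbon) | COC1O[C@H]2[C@@H]3[C@H]1[C@H](O)[C@H](C)C[C@H]3[C@@H](C)CO[C@@]2(C)CO[Si](c4ccccc4)(c4ccccc4)C(C)(C)C | intermediate
26 | Ci acetate | COC1O[C@H]2[C@@H]3[C@H]1[C@H](OC(C)=O)[C@H](C)C[C@H]3[C@@H](C)CO[C@@]2(C)CO[Si](c4ccccc4)(c4ccccc4)C(C)(C)C | intermediate
27 | primary alcohol | COC1O[C@H]2[C@@H]3[C@H]1[C@H](OC(C)=O)[C@H](C)C[C@H]3[C@@H](C)CO[C@@]2(C)CO | intermediate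
28 | aldehyde at Cn | COC1O[C@H]2[C@@H]3[C@H]1[C@H](OC(C)=O)[C@H](C)C[C@H]3[C@@H](C)CO[C@@]2(C)C=O | intermediate
29 | homoallylic alcohol | COC1O[C@H]2[C@@H]3[C@H]1[C@H](OC(C)=O)[C@H](C)C[C@H]3[C@@H](C)CO[C@@]2(C)[C@H](O)CC=C | intermediate
30 | Cn–OTES ether | COC1O[C@H]2[C@@H]3[C@H]1[C@H](OC(C)=O)[C@H](C)C[C@H]3[C@@H](C)CO[C@@]2(C)[C@H](O[Si](CC)(CC)CC)CC=C | intermediate
31 | aldehyde at Cp | COC1O[C@H]2[C@@H]3[C@H]1[C@H](OC(C)=O)[C@H](C)C[C@H]3[C@@H](C)CO[C@@]2(C)[C@H](O[Si](CC)(CC)CC)CC=O | intermediate
32 | 2-bromo-3-(trimethylsilyl)prop-1-ene | C=C(Br)C[Si](C)(C)C | starting material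
33 | bis-TES allylsilane (Cp epimers) | COC1O[C@H]2[C@@H]3[C@H]1[C@H](OC(C)=O)[C@H](C)C[C@H]3[C@@H](C)CO[C@@]2(C)[C@H](O[Si](CC)(CC)CC)CC(O[Si](CC)(CC)CC)C(=C)C[Si](C)(C)C | intermediate
34 | macrocycle (bis-TES) | C=C1C[C@@H]2O[C@H]3[C@H]4[C@@H](C[C@@H](C)[C@@H](OC(C)=O)[C@H]42)[C@@H](C)CO[C@@]3(C)[C@H](O[Si](CC)(CC)CC)CC1O[Si](CC)(CC)CC | intermediate
35 | diol | C=C1C[C@@H]2O[C@H]3[C@H]4[C@@H](C[C@@H](C)[C@@H](OC(C)=O)[C@H]42)[C@@H](C)CO[C@@]3(C)[C@H](O)CC1O | intermediate
36 | hydroxy-enone | C=C1C[C@@H]2O[C@H]3[C@H]4[C@@H](C[C@@H](C)[C@@H](OC(C)=O)[C@H]42)[C@@H](C)CO[C@@]3(C)[C@H](O)CC1=O | intermediate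
37 | asbestinin 16 | C=C1C[C@@H]2O[C@H]3[C@H]4[C@@H](C[C@@H](C)[C@@H](OC(C)=O)[C@H]42)[C@@H](C)CO[C@@]3(C)[C@H](OC(=O)CCCCCCC)CC1=O | target

---

**Totals**
- Total steps: 31.
- Longest linear sequence: 27, running from (S)-lactic acid (compound 5) through Step 31.

**Three steps most likely to fail**
1. **Step 13 (ester-tethered intramolecular Diels–Alder).** The dienophile is unactivated, the trans-fused lactone may compete, and the facial selectivity may be mismatched with the Ck centre.
   - Fallback: build the cyclohexene by an intermolecular Diels–Alder of a (5S)-substituted butenolide (from the same Cd carbinol) with a 1-acetoxy-2-methyl diene, then adjust Ci by oxidation/reduction.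
2. **Step 28 (macrocyclic Sakurai).** A 9-endo closure onto a bridged oxocarbenium ion, using an α-silyloxy-substituted 2-substituted allylsilane, may give oligomers or desilylated product.
   - Fallback: make Cc–Cb by intermolecular allylation of acetal 22 with a 2-(silylmethyl)allyl ether, then close the ring at Cn–Co by intramolecular Nozaki–Hiyama–Kishi or aldol macrocyclisation.
3. **Step 15 (tertiary alkoxy-triflate etherification to the oxepane).** The 7-exo closure onto a hindered tertiary alcohol may give elimination or a cyclic triflate.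
   - Fallback: carry an isopropenyl group on Cd instead of the tertiary carbinol, epoxidise it, and close the oxepane by acid-promoted 7-exo opening of the epoxide at Cm by the CH2OH.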